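# Proposed synthesis of CNP0193334.1: ring A by thiophene dioxide Diels–Alder on the anti dimer of cyclobutadiene

## The problem

The target is a 2-O-alkyl glycerol whose octyl chain ends on a tetracyclic hydrocarbon: cyclohexane ring A is fused through one bond (C1–C8) to a ladder of three cyclobutanes, B (C1, C2, C7, C8), C (C2, C3, C6, C7) and D (C3, C4, C5, C6). C9–C12 complete ring A (C9 on C8, C12 on C1) and the chain sits on C11; these locants are kept fixed for every intermediate. All fusions are cis and neighbouring rings are anti across each cyclobutane, so C1, C2, C3, C6, C7 and C8 form one rigid staircase. Without the chain the tetracycle is meso, so C11 alone makes the molecule chiral and the absolute configuration is a desymmetrisation problem. C11 is 1,3 to C1 and 1,4 to C8, its chain is cis to ring B, and neither C11 epimer is clearly favoured, so a temporary stereocenter next to C11 has to control it. The bicyclo[2.2.0]hexane units are highly strained: prolonged heating, carbocations beside the ladder, hydrogenolysis catalysts and slow radical chemistry at C9 and C12 (cyclobutylcarbinyl positions) must be avoided. The glycerol part is an achiral 1,3-diol that needs one protecting group stable to organomagnesium, hydride, fluoride and tin hydride reagents. The enabling feature is that ring A shares only C1–C8 with the ladder: C1–C12 and C8–C9 are the two bonds a four-carbon diene forms on a cyclobutene, and the ladder without ring A is the anti dimer of cyclobutadiene.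

## Retrosynthesis

**22 to 21.** The two acetal C–O bonds of the glycerol unit are the last to be cleaved. A benzylidene acetal is chosen because the 1,3-dioxane 12 is commercial with only O-2 of glycerol free, and it survives every reagent of the route. The forward step is mild aqueous acid.

**21 back to 16 (through 20, 19, 18, 17).** Oxygens are put back on C9 and C12 and the C4=C5 alkene is put back in ring D. The C12 oxygen is the control element next to C11; the C9 oxygen is the carbonyl that activates C11 as an acceptor. Forward, ketone 16 is reduced to alcohol 17, the ring D alkene is saturated with diimide to give 18, the silyl ether is removed to give diol 19, and both hydroxyls leave together from bis-xanthate 20. Diimide is placed at 17 because no enone or carbonyl is then present and no hydrogenolysis catalyst is needed.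

**16 to 11 and 14 (via 15).** The C11–chain bond is cut. Cutting inside the chain or at the ether oxygen would leave C11 to be set on a ring-bound stub and add linear steps on the ladder. This cut gives enone 11 and bromide 14, which is made in one step and is used as its Grignard reagent 15. The forward reaction must add to C11 anti to the C12 silyloxy group.

**14 to 12 and 13.** The ether C–O bond is cut. 1,8-Dibromooctane 13 in excess gives the bromo ether directly, with no protecting-group steps on a bromo alcohol.

**11 to 10 to 8 (via 9).** Both C–O bonds at C9 and C12 come from one molecule of O2. The meso diene 8 has enantiotopic termini; 1,4-dioxygenation to endoperoxide 9 followed by a Kornblum–DeLaMare rearrangement under a chiral base tells them apart and gives carbonyl at C9 and carbinol at C12 in 10, which is silylated to 11. Hydroboration or epoxidation of a ring A alkene would give neither the acceptor nor the neighbouring oxygen. The forward reaction needs singlet oxygen to add anti to ring B and the base to choose one bridgehead hydrogen.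

**8 to 3 and 6 (via 7), the key cut.** C1–C12 and C8–C9 are cut. Cutting ladder rungs instead would require [2+2] photochemistry with a syn/anti question at every rung. This cut keeps all three cyclobutanes in a known C8H8 hydrocarbon, 3, and delivers ring A as a 1,3-diene, which the previous paragraph needs. The forward reaction needs mono-addition, attack on the exo face of one cyclobutene, and low temperature; the sulfone-bridged adduct 7 loses SO2 on the way.

**3 to 1 (via 2); 6 to 4 (via 5).** The central cyclobutane of 3 is cut into two C4 units: two molecules of cis-3,4-dichlorocyclobutene 1 are coupled reductively, through dichloride 2, with loss of all four chlorines. Lithium amalgam is specified because it is known to favour the anti dimer by a stepwise organometallic coupling, whereas sodium amalgam releases cyclobutadiene and favours the syn isomer. Thiophene 4 is oxidised twice at sulfur, through S-oxide 5, to give 6.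

## Roads not taken

**Alternative 1:** The cut removes all four rungs (C1–C8, C2–C7, C3–C6, C4–C5) and leads to acyclic tetraene A1, in which C11 is the only stereocenter. Forward, irradiation with (CuOTf)2·C6H6 (monovalent copper) would add the two diene arms to each other twice to give tetracycle A2.
- Merits: four rings and six stereocenters in one operation; C11 is made on an open chain by standard methods; no desymmetrisation and no temporary oxygens. In step count this road is clearly better than the chosen one.
- Weak points: the copper-templated [2+2] is dependable for 1,6-dienes, but the first closure here needs a 1,7-diene to form ring A. The second closure involves a cis-1,2-divinylcyclobutane, a 1,5-diene whose photo-[2+2] prefers the crossed bicyclo[2.1.1] mode. Conjugated dienes also isomerise and dimerise under these conditions. The remote C11 centre would have to dictate the folding sense of the whole ladder.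
- Comparison: the chosen plan is longer, but each bond-forming event has a close model and each stereochemical relationship is set under adjacent control.

**Alternative 2:** The cut is at C1–C8 and C2–C7, made by an electrocyclic cascade. Diyne A3 is semireduced to tetraene A4, which closes by conrotatory 8π and then disrotatory 6π steps; the intended product is meso diallyl diene A5. Ring A would follow by ring-closing metathesis and rings C and D by a later photoclosure.
- Merits: a thermal cascade near room temperature from a linear precursor; no strained reagent, no mercury, easy to scale. In starting-material cost it is better than the chosen plan.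
- Weak points: orbital symmetry works against it. An E,Z,Z,E tetraene places the two terminal substituents trans, so the cascade should give the racemic trans isomer A6, not A5. The cis A/B fusion would need the harder E,Z,Z,Z geometry. Ring A then carries only an isolated, symmetric C10=C11 alkene with no neighbouring control element, and a photochemical 4π closure is still required.
- Comparison: the chosen plan buys the whole ladder in one ground-state dimerisation and brings ring A in as a diene that can be desymmetrised.

**Alternative 3:** The cut is at the C/D fusion bond C3–C6. Tricyclic triene A7, derived from cyclooctatetraene A9, would be irradiated so that its cyclohexadiene closes by disrotatory 4π cyclisation to meso diene A8.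
- Merits: cheap feedstock; the photoisomerisation of the parent bicyclic diene is a model; closure away from ring B should give the anti ladder. It avoids both the unstable sulfone 6 and dichloride 1, which is itself made from cyclooctatetraene A9; in this respect it is better.
- Weak points: the same chromophore opens photochemically to a monocyclic eight-membered triene, and the cyclobutene product is itself photolabile, so conversion must be kept low. A8, like A5, offers only the symmetric C10=C11 alkene for placing the chain, beside a more reactive cyclobutene.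
- Comparison: the chosen plan uses no photochemical C–C bond formation, and its key product carries the ring A diene that makes the singlet oxygen and Kornblum–DeLaMare sequence possible.

Key step: step 3

## Route

Assumption: the lithium amalgam coupling of 1 is taken to run through dichloride 2 and not through free cyclobutadiene; 2 is written as the isomer that can close to the anti ladder.

Assumption: the sense of induction of the cinchona base on the new meso endoperoxide 9 cannot be predicted with confidence; the quinidine-derived catalyst is written, and its quinine-derived pseudoenantiomer (9-O-acetylcupreine) is used instead if a first test shows the opposite sense.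

Assumption: 12 is used as the commercial cis isomer; its ring configuration is lost in step 13 and has no bearing on the route.

Step 1
Reactants: 1 cis-3,4-dichlorocyclobutene (two molecules are joined; the second is entered below)
Product: 3 anti-tricyclo[4.2.0.0(2,5)]octa-3,7-diene (anti dimer of cyclobutadiene, meso), via dichloro dimer 2 (not isolated)
Conditions: Li/Hg (0.5% Li, 2.2 equiv Li per 1), Et2O, 20 °C; fractional distillation
Reagents that add atoms: cis-3,4-dichlorocyclobutene (the second molecule of 1), Cl[C@H]1C=C[C@H]1Cl
Why: Reductive Wurtz-type coupling (2 C4H4Cl2 + 4 Li → C8H8 + 4 LiCl) is the established preparation of the cyclobutadiene dimers, and lithium amalgam is known to favour the anti isomer. Reductive lithiation of one allylic chloride and invertive coupling with a second molecule of 1 should give dichloride 2, and a second lithiation with intramolecular displacement of the remaining chloride closes the central cyclobutane. Each cyclobutene is cis-fused by necessity, the anti relationship follows from the like configuration of the two ring-joining carbons of 2, and the minor syn isomer should be removable by spinning-band distillation or preparative gas chromatography.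

Step 2
Reactants: 4 thiophene
Product: 6 thiophene 1,1-dioxide, via thiophene 1-oxide 5 (not isolated)
Conditions: dimethyldioxirane (3 equiv), acetone, −20 °C, dark; volatiles removed at −40 °C; taken up in cold CH2Cl2 and used at once
Reagents that add atoms: dimethyldioxirane, CC1(C)OO1
Why: Electrophilic oxygen transfer to sulfur, twice, under neutral conditions is the known route to the parent dioxide. The compound dimerises at room temperature, so it is made and kept cold.

Step 3
Reactants: 3 anti-tricyclo[4.2.0.0(2,5)]octa-3,7-diene (4 equiv), 6 thiophene 1,1-dioxide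
Product: 8 meso tetracyclo[6.4.0.0(2,7).0(3,6)]dodeca-4,9,11-triene, via sulfone-bridged cycloadduct 7 (not isolated)
Conditions: cold CH2Cl2 solution of 6 added slowly to 3, CH2Cl2, −30 → 20 °C, dark; excess 3 and solvent removed at ≤ 0 °C under vacuum; 8 used at once
Reagents that add atoms: none
Why: The sulfone-lowered, non-aromatic diene 6 and the strained cis-alkene of 3 should combine in an inverse-electron-demand suprafacial [4+2] cycloaddition to give cycloadduct 7, a 7-thiabicyclo[2.2.1]hept-2-ene 7,7-dioxide. Adduct 7 should then lose SO2 at or below room temperature by a thermally allowed cheletropic extrusion, driven by strain release and gas loss, leaving ring A as a cyclohexa-1,3-diene. The closest known reaction type is the cycloaddition and SO2 extrusion of thiophene 1,1-dioxides with cyclobutenes, cyclopropenes and norbornenes. Ring A closes by intermolecular [4+2] annulation, with C1–C12 and C8–C9 formed in the same event, followed by loss of the one-atom bridge. The new stereocenters C1 and C8 are cis because the addition is suprafacial on a cis-alkene, and attack on the convex (exo) face of the bicyclo[2.2.0]hexene, away from the far cyclobutene, places ring A anti to ring C across ring B. Both partners are symmetric, so there is no regiochemistry, the orientation of the sulfone bridge is erased on extrusion, and 8 is meso. The step needs mono- over bis-addition, which the excess of recoverable 3 secures, and cycloaddition over self-dimerisation of 6, which slow addition of dilute 6 to concentrated strained alkene secures. It is run and worked up cold because the bicyclo[4.2.0]octa-2,4-diene unit of 8 can open by 6π electrocyclic reaction on warming.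

Step 4
Reactants: 8 meso tetracyclo[6.4.0.0(2,7).0(3,6)]dodeca-4,9,11-triene
Product: 10 12-hydroxytetracyclo[6.4.0.0(2,7).0(3,6)]dodeca-4,10-dien-9-one (hydroxyl anti to ring B; the enantiomer drawn in the compound list), via endoperoxide 9 (not isolated)
Conditions: O2, tetraphenylporphyrin (cat.), visible light, CH2Cl2, −78 °C; Ar purge; then 9-O-acetylcupreidine (10 mol%), −20 → 20 °C
Reagents that add atoms: dioxygen, O=O
Why: Singlet oxygen should add [4+2] to the ring A diene far faster than it touches the cyclobutene, from the face anti to ring B, which fixes the C12 oxygen on that face. The chiral base then removes one of the two enantiotopic bridgehead hydrogens (C9–H) with O–O cleavage, an enantioselective Kornblum–DeLaMare desymmetrisation of a meso endoperoxide, and so sets the absolute configuration. Telescoping avoids isolating a strained peroxide.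

Step 5
Reactants: 10 12-hydroxytetracyclo[6.4.0.0(2,7).0(3,6)]dodeca-4,10-dien-9-one
Product: 11 12-(tert-butyldimethylsilyloxy)tetracyclo[6.4.0.0(2,7).0(3,6)]dodeca-4,10-dien-9-one
Conditions: TBSCl, imidazole, DMF, 0 → 20 °C
Reagents that add atoms: tert-butyldimethylsilyl chloride, CC(C)(C)[Si](C)(C)Cl
Why: Standard silylation of a secondary alcohol; the bulky silyl ether protects the hydroxyl and provides the steric bias for step 7.

Step 6
Reactants: 12 cis-2-phenyl-1,3-dioxan-5-ol, 13 1,8-dibromooctane (4 equiv)
Product: 14 cis-5-[(8-bromooctyl)oxy]-2-phenyl-1,3-dioxane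
Conditions: NaH, Bu4NI (cat.), DMF, 0 → 20 °C
Reagents that add atoms: none
Why: Williamson etherification of the sodium alkoxide with a primary bromide; the excess of dibromide suppresses double substitution and is recovered.

Step 7
Reactants: 11 12-(tert-butyldimethylsilyloxy)tetracyclo[6.4.0.0(2,7).0(3,6)]dodeca-4,10-dien-9-one, 14 cis-5-[(8-bromooctyl)oxy]-2-phenyl-1,3-dioxane
Product: 16 12-(tert-butyldimethylsilyloxy)-11-{8-[(cis-2-phenyl-1,3-dioxan-5-yl)oxy]octyl}tetracyclo[6.4.0.0(2,7).0(3,6)]dodec-4-en-9-one (chain trans to the silyloxy group and cis to ring B), via alkylmagnesium bromide 15 (not isolated)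
Conditions: 14, Mg, THF, 40 °C; then slow addition to 11, CuBr·SMe2 (20 mol%), THF, −78 → −40 °C; aq. NH4Cl/NH3
Reagents that add atoms: none
Why: Copper-catalysed conjugate addition of a Grignard reagent to a cyclohexenone. The organocopper should attack C11 anti to the neighbouring C12 silyloxy group, the usual outcome for 4-silyloxycyclohexenones, which puts the chain cis to ring B as the target requires. C8 stays cis-fused because the trans fusion is much more strained.

Step 8
Reactants: 16 the ketone of step 7
Product: 17 12-(tert-butyldimethylsilyloxy)-11-{8-[(cis-2-phenyl-1,3-dioxan-5-yl)oxy]octyl}tetracyclo[6.4.0.0(2,7).0(3,6)]dodec-4-en-9-ol (mixture of C9 epimers)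
Conditions: NaBH4, MeOH/THF, 0 °C
Reagents that add atoms: none
Why: Hydride reduction of a ketone; the configuration at C9 is irrelevant because this oxygen is removed in step 12.

Step 9
Reactants: 17 the alcohol of step 8
Product: 18 12-(tert-butyldimethylsilyloxy)-11-{8-[(cis-2-phenyl-1,3-dioxan-5-yl)oxy]octyl}tetracyclo[6.4.0.0(2,7).0(3,6)]dodecan-9-ol
Conditions: 2-nitrobenzenesulfonohydrazide (excess), Et3N, CH2Cl2, 20 °C
Reagents that add atoms: none
Why: Diimide generated in the flask transfers two hydrogens in a concerted syn fashion to the strained cyclobutene, the only alkene left. No metal catalyst is involved, so neither the benzylidene acetal nor the cyclobutane bonds are at risk of hydrogenolysis.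

Step 10
Reactants: 18 the saturated silyl ether of step 9
Product: 19 11-{8-[(cis-2-phenyl-1,3-dioxan-5-yl)oxy]octyl}tetracyclo[6.4.0.0(2,7).0(3,6)]dodecane-9,12-diol
Conditions: Bu4NF, THF, 20 → 40 °C
Reagents that add atoms: none
Why: Fluoride cleavage of a secondary silyl ether; the acetal and the hydrocarbon core are inert to it.

Step 11
Reactants: 19 the diol of step 10
Product: 20 O,O'-(11-{8-[(cis-2-phenyl-1,3-dioxan-5-yl)oxy]octyl}tetracyclo[6.4.0.0(2,7).0(3,6)]dodecane-9,12-diyl) bis(S-methyl dithiocarbonate)
Conditions: NaH, CS2, imidazole (cat.), THF, 0 → 20 °C; then MeI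
Reagents that add atoms: carbon disulfide, S=C=S; iodomethane, CI
Why: Xanthate formation through the alkoxides is reliable for hindered secondary alcohols, and one molecule each of CS2 and MeI is taken up per hydroxyl. The 1,4-relationship of the two groups rules out cyclic thiocarbonate formation.

Step 12
Reactants: 20 the bis-xanthate of step 11
Product: 21 cis-2-phenyl-5-{[8-(tetracyclo[6.4.0.0(2,7).0(3,6)]dodecan-11-yl)octyl]oxy}-1,3-dioxane
Conditions: Bu3SnH (excess, ≥ 0.5 M), Et3B, air, toluene, 0 → 20 °C
Reagents that add atoms: none
Why: Double Barton–McCombie deoxygenation. The secondary radicals at C9 and C12 should take hydrogen from concentrated stannane at or below room temperature much faster than a cyclobutylcarbinyl radical opens. C11 and the ladder stereocenters are not involved.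

Step 13
Reactants: 21 the benzylidene acetal of step 12
Product: 22 2-{[8-(tetracyclo[6.4.0.0(2,7).0(3,6)]dodecan-11-yl)octyl]oxy}propane-1,3-diol (CNP0193334.1)
Conditions: AcOH/H2O/THF (4:1:1), 45 °C
Reagents that add atoms: none
Why: Acid hydrolysis of a benzylidene acetal of a 1,3-diol; the saturated ladder is stable to dilute acid at this temperature, and the glycerol oxygens are those already present.

## Compound list

1 | cis-3,4-dichlorocyclobutene | Cl[C@H]1C=C[C@H]1Cl | starting material
2 | trans,trans-4,4'-dichloro-1,1'-bi(cyclobut-2-en-1-yl), the C2-symmetric diastereomer with like configuration at the two ring-joining carbons (racemic, one enantiomer drawn) | Cl[C@@H]1C=C[C@H]1[C@@H]1C=C[C@H]1Cl | intermediate (not isolated)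
3 | anti-tricyclo[4.2.0.0(2,5)]octa-3,7-diene (meso) | C2=C[C@H]1[C@@H]3C=C[C@@H]3[C@@H]21 | intermediate
4 | thiophene | c1ccsc1 | starting material
5 | thiophene 1-oxide | O=S1C=CC=C1 | intermediate (not isolated)
6 | thiophene 1,1-dioxide | O=S1(=O)C=CC=C1 | intermediate
7 | sulfone-bridged cycloadduct: C9 and C12 of 8 joined by an SO2 bridge on the face anti to ring B (7-thiabicyclo[2.2.1]hept-2-ene 7,7-dioxide fused to the ladder) | C1=C[C@H]4[C@@H]2[C@H]([C@@H]1S4(=O)=O)[C@H]1[C@@H]3C=C[C@@H]3[C@@H]21 | intermediate (not isolated)
8 | meso tetracyclo[6.4.0.0(2,7).0(3,6)]dodeca-4,9,11-triene (cis-anti-cis-anti-cis) | C1=C[C@@H]2[C@H](C=C1)[C@H]1[C@@H]3C=C[C@@H]3[C@@H]21 | intermediate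
9 | 9,12-epidioxytetracyclo[6.4.0.0(2,7).0(3,6)]dodeca-4,10-diene (peroxide bridge anti to ring B, meso) | C1=C[C@H]4[C@@H]2[C@H]([C@@H]1OO4)[C@H]1[C@@H]3C=C[C@@H]3[C@@H]21 | intermediate (not isolated)
10 | 12-hydroxytetracyclo[6.4.0.0(2,7).0(3,6)]dodeca-4,10-dien-9-one (hydroxyl anti to ring B) | C1=CC(=O)[C@@H]2[C@H]([C@@H]1O)[C@H]1[C@@H]3C=C[C@@H]3[C@@H]21 | intermediate
11 | 12-(tert-butyldimethylsilyloxy)tetracyclo[6.4.0.0(2,7).0(3,6)]dodeca-4,10-dien-9-one | C1=CC(=O)[C@@H]2[C@H]([C@@H]1O[Si](C)(C)C(C)(C)C)[C@H]1[C@@H]3C=C[C@@H]3[C@@H]21 | intermediate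
12 | cis-2-phenyl-1,3-dioxan-5-ol | c1ccccc1[C@H]1OC[C@H](CO1)O | starting material
13 | 1,8-dibromooctane | BrCCCCCCCCBr | starting material
14 | cis-5-[(8-bromooctyl)oxy]-2-phenyl-1,3-dioxane | c1ccccc1[C@H]1OC[C@H](CO1)OCCCCCCCCBr | intermediate
15 | {8-[(cis-2-phenyl-1,3-dioxan-5-yl)oxy]octyl}magnesium bromide | c1ccccc1[C@H]1OC[C@H](CO1)OCCCCCCCC[Mg]Br | intermediate (not isolated)
16 | 12-(tert-butyldimethylsilyloxy)-11-{8-[(cis-2-phenyl-1,3-dioxan-5-yl)oxy]octyl}tetracyclo[6.4.0.0(2,7).0(3,6)]dodec-4-en-9-one (11,12-trans, chain cis to ring B) | c1ccccc1[C@H]1OC[C@H](CO1)OCCCCCCCC[C@H]1CC(=O)[C@@H]2[C@H]([C@@H]1O[Si](C)(C)C(C)(C)C)[C@H]1[C@@H]3C=C[C@@H]3[C@@H]21 | intermediate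
17 | the corresponding dodec-4-en-9-ol (C9 epimers) | c1ccccc1[C@H]1OC[C@H](CO1)OCCCCCCCC[C@H]1CC(O)[C@@H]2[C@H]([C@@H]1O[Si](C)(C)C(C)(C)C)[C@H]1[C@@H]3C=C[C@@H]3[C@@H]21 | intermediate
18 | the corresponding saturated dodecan-9-ol (C9 epimers) | c1ccccc1[C@H]1OC[C@H](CO1)OCCCCCCCC[C@H]1CC(O)[C@@H]2[C@H]([C@@H]1O[Si](C)(C)C(C)(C)C)[C@H]1[C@@H]3CC[C@@H]3[C@@H]21 | intermediate
19 | 11-{8-[(cis-2-phenyl-1,3-dioxan-5-yl)oxy]octyl}tetracyclo[6.4.0.0(2,7).0(3,6)]dodecane-9,12-diol (C9 epimers) | c1ccccc1[C@H]1OC[C@H](CO1)OCCCCCCCC[C@H]1CC(O)[C@@H]2[C@H]([C@@H]1O)[C@H]1[C@@H]3CC[C@@H]3[C@@H]21 | intermediate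
20 | 9,12-bis(S-methyl dithiocarbonate) of 19 | c1ccccc1[C@H]1OC[C@H](CO1)OCCCCCCCC[C@H]1CC(OC(=S)SC)[C@@H]2[C@H]([C@@H]1OC(=S)SC)[C@H]1[C@@H]3CC[C@@H]3[C@@H]21 | intermediate
21 | cis-2-phenyl-5-{[8-(tetracyclo[6.4.0.0(2,7).0(3,6)]dodecan-11-yl)octyl]oxy}-1,3-dioxane | c1ccccc1[C@H]1OC[C@H](CO1)OCCCCCCCC[C@H]1CC[C@@H]2[C@H](C1)[C@H]1[C@@H]3CC[C@@H]3[C@@H]21 | intermediate
22 | 2-{[8-(tetracyclo[6.4.0.0(2,7).0(3,6)]dodecan-11-yl)octyl]oxy}propane-1,3-diol (CNP0193334.1) | OCC(CO)OCCCCCCCC[C@H]1CC[C@@H]2[C@H](C1)[C@H]1[C@@H]3CC[C@@H]3[C@@H]21 | target

## Step count and risks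

Total: 13 steps. Longest linear sequence: 11 steps (1, 3, 4, 5, 7, 8, 9, 10, 11, 12, 13); steps 2 and 6 are one-step side branches.

**Step 3 (key step).** Self-dimerisation of 6 may outrun the cycloaddition, a second addition to the remaining cyclobutene may consume product, or the diene of 8 may open to a ring-opened triene during isolation. The fallback sets out from 3 and returns at 8. Dimer 3 is treated near room temperature with 2,3,4,5-tetrachlorothiophene 1,1-dioxide, a storable and much more reactive diene of the same class, which should give 9,10,11,12-tetrachlorotetracyclo[6.4.0.0(2,7).0(3,6)]dodeca-4,9,11-triene F1 after spontaneous SO2 loss. The four vinylic chlorines are then removed with sodium and tert-butanol in THF, stopped before the diene is reduced further, to give 8.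

**Step 4.** The chiral base may discriminate poorly between the two bridgehead hydrogens of an endoperoxide class on which it has not been tried, or background rearrangement may lower the enantiomeric purity. The fallback sets out from 8 and returns at 11. After photooxygenation as in step 4, thiourea in methanol reduces 9 to meso tetracyclo[6.4.0.0(2,7).0(3,6)]dodeca-4,10-diene-9,12-diol F2. Lipase-catalysed acetylation with vinyl acetate desymmetrises it to the 9-acetate 12-ol F3. Silylation with TBSCl and imidazole gives the 9-acetoxy-12-silyloxy diene F4, and K2CO3 in methanol frees the 12-silyloxy-9-ol F5. Oxidation of this allylic alcohol with MnO2 gives 11. Either sense of enzymatic selectivity can be used by choosing which oxygen is silylated and which is oxidised.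

**Step 7.** Facial selectivity may be poor. The anti-to-silyloxy preference points the nucleophile to the face that carries ring B, while the convex-face preference of a cis-fused bicyclo[4.2.0] enone points the other way, so the C11 epimer may form in quantity. The fallback sets out from 16 (as the epimer mixture) and returns at 19. Deprotonation of 16 with lithium diisopropylamide in THF at −78 °C and dehydrogenation in the same flask with N-tert-butylbenzenesulfinimidoyl chloride should give the 11-alkyl-12-silyloxy-dodeca-4,10-dien-9-one F6, which erases C11. Bu4NF then gives the 12-hydroxy dienone F7. Hydrogenation with [Ir(cod)(PCy3)(py)]PF6 in CH2Cl2 is directed by the C12 hydroxyl: it should deliver hydrogen to C11 on the hydroxyl face, which is also the convex face, and saturate the cyclobutene, giving the 12-hydroxy-11-alkyl-dodecan-9-one F8 with the chain cis to ring B. NaBH4 then gives 19.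

**Step 12.** Ring opening of ring B by β-scission may compete with hydrogen transfer, since both radicals are cyclobutylcarbinyl and two are generated per molecule. The fallback sets out from 16 and returns at 21; it removes the C9 oxygen by anionic chemistry so that only one radical is formed. Diimide from dipotassium azodicarboxylate and AcOH saturates the cyclobutene of 16 to give the 12-silyloxy-11-alkyl-dodecan-9-one F9. The ketone is reduced to methylene by the silyl-hydrazone variant of the Wolff–Kishner reduction (1,2-bis(tert-butyldimethylsilyl)hydrazine, cat. Sc(OTf)3; then KOt-Bu, t-BuOH, DMSO, ≤ 80 °C), giving the 12-silyloxy-11-alkyl-dodecane F10. Bu4NF gives the 11-alkyl-dodecan-12-ol F11, and NaH, CS2 and MeI give its S-methyl xanthate F12. Bu3SnH with Et3B and air at 0 °C then gives 21.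

## Further compounds

F1 | step 3 | 9,10,11,12-tetrachlorotetracyclo[6.4.0.0(2,7).0(3,6)]dodeca-4,9,11-triene | ClC1=C(Cl)[C@@H]2[C@H](C(Cl)=C1Cl)[C@H]1[C@@H]3C=C[C@@H]3[C@@H]21
F2 | step 4 | meso tetracyclo[6.4.0.0(2,7).0(3,6)]dodeca-4,10-diene-9,12-diol (both hydroxyls anti to ring B) | C1=C[C@H](O)[C@@H]2[C@H]([C@@H]1O)[C@H]1[C@@H]3C=C[C@@H]3[C@@H]21
F3 | step 4 | 12-hydroxytetracyclo[6.4.0.0(2,7).0(3,6)]dodeca-4,10-dien-9-yl acetate | C1=C[C@H](OC(C)=O)[C@@H]2[C@H]([C@@H]1O)[C@H]1[C@@H]3C=C[C@@H]3[C@@H]21
F4 | step 4 | 12-(tert-butyldimethylsilyloxy)tetracyclo[6.4.0.0(2,7).0(3,6)]dodeca-4,10-dien-9-yl acetate | C1=C[C@H](OC(C)=O)[C@@H]2[C@H]([C@@H]1O[Si](C)(C)C(C)(C)C)[C@H]1[C@@H]3C=C[C@@H]3[C@@H]21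
F5 | step 4 | 12-(tert-butyldimethylsilyloxy)tetracyclo[6.4.0.0(2,7).0(3,6)]dodeca-4,10-dien-9-ol | C1=C[C@H](O)[C@@H]2[C@H]([C@@H]1O[Si](C)(C)C(C)(C)C)[C@H]1[C@@H]3C=C[C@@H]3[C@@H]21
F6 | step 7 | 12-(tert-butyldimethylsilyloxy)-11-{8-[(cis-2-phenyl-1,3-dioxan-5-yl)oxy]octyl}tetracyclo[6.4.0.0(2,7).0(3,6)]dodeca-4,10-dien-9-one | c1ccccc1[C@H]1OC[C@H](CO1)OCCCCCCCCC1=CC(=O)[C@@H]2[C@H]([C@@H]1O[Si](C)(C)C(C)(C)C)[C@H]1[C@@H]3C=C[C@@H]3[C@@H]21
F7 | step 7 | 12-hydroxy-11-{8-[(cis-2-phenyl-1,3-dioxan-5-yl)oxy]octyl}tetracyclo[6.4.0.0(2,7).0(3,6)]dodeca-4,10-dien-9-one | c1ccccc1[C@H]1OC[C@H](CO1)OCCCCCCCCC1=CC(=O)[C@@H]2[C@H]([C@@H]1O)[C@H]1[C@@H]3C=C[C@@H]3[C@@H]21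
F8 | step 7 | 12-hydroxy-11-{8-[(cis-2-phenyl-1,3-dioxan-5-yl)oxy]octyl}tetracyclo[6.4.0.0(2,7).0(3,6)]dodecan-9-one (chain cis to ring B, trans to hydroxyl) | c1ccccc1[C@H]1OC[C@H](CO1)OCCCCCCCC[C@H]1CC(=O)[C@@H]2[C@H]([C@@H]1O)[C@H]1[C@@H]3CC[C@@H]3[C@@H]21
F9 | step 12 | 12-(tert-butyldimethylsilyloxy)-11-{8-[(cis-2-phenyl-1,3-dioxan-5-yl)oxy]octyl}tetracyclo[6.4.0.0(2,7).0(3,6)]dodecan-9-one | c1ccccc1[C@H]1OC[C@H](CO1)OCCCCCCCC[C@H]1CC(=O)[C@@H]2[C@H]([C@@H]1O[Si](C)(C)C(C)(C)C)[C@H]1[C@@H]3CC[C@@H]3[C@@H]21
F10 | step 12 | 12-(tert-butyldimethylsilyloxy)-11-{8-[(cis-2-phenyl-1,3-dioxan-5-yl)oxy]octyl}tetracyclo[6.4.0.0(2,7).0(3,6)]dodecane | c1ccccc1[C@H]1OC[C@H](CO1)OCCCCCCCC[C@H]1CC[C@@H]2[C@H]([C@@H]1O[Si](C)(C)C(C)(C)C)[C@H]1[C@@H]3CC[C@@H]3[C@@H]21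
F11 | step 12 | 11-{8-[(cis-2-phenyl-1,3-dioxan-5-yl)oxy]octyl}tetracyclo[6.4.0.0(2,7).0(3,6)]dodecan-12-ol | c1ccccc1[C@H]1OC[C@H](CO1)OCCCCCCCC[C@H]1CC[C@@H]2[C@H]([C@@H]1O)[C@H]1[C@@H]3CC[C@@H]3[C@@H]21
F12 | step 12 | S-methyl O-(11-{8-[(cis-2-phenyl-1,3-dioxan-5-yl)oxy]octyl}tetracyclo[6.4.0.0(2,7).0(3,6)]dodecan-12-yl) dithiocarbonate | c1ccccc1[C@H]1OC[C@H](CO1)OCCCCCCCC[C@H]1CC[C@@H]2[C@H]([C@@H]1OC(=S)SC)[C@H]1[C@@H]3CC[C@@H]3[C@@H]21
A1 | alternative 1 | (3E,9E)-6-[8-(tert-butyldimethylsilyloxy)octyl]dodeca-1,3,9,11-tetraene | CC(C)(C)[Si](C)(C)OCCCCCCCC[C@H](C/C=C/C=C)CC/C=C/C=C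
A2 | alternative 1 | 10-[8-(tert-butyldimethylsilyloxy)octyl]tetracyclo[6.4.0.0(2,7).0(3,6)]dodecane (target configuration) | CC(C)(C)[Si](C)(C)OCCCCCCCC[C@H]1CC[C@@H]2[C@H](C1)[C@H]1[C@@H]3CC[C@@H]3[C@@H]21
A3 | alternative 2 | (4E,10E)-tetradeca-1,4,10,13-tetraene-6,8-diyne | C=CC/C=C/C#CC#C/C=C/CC=C
A4 | alternative 2 | (4E,6Z,8Z,10E)-tetradeca-1,4,6,8,10,13-hexaene | C=CC/C=C/C=C\C=C/C=C/CC=C
A5 | alternative 2 | meso exo-cis-7,8-diallylbicyclo[4.2.0]octa-2,4-diene | C=CC[C@@H]2[C@H](CC=C)[C@H]1C=CC=C[C@@H]21
A6 | alternative 2 | trans-7,8-diallyl-cis-bicyclo[4.2.0]octa-2,4-diene (racemic, one enantiomer drawn) | C=CC[C@H]2[C@H](CC=C)[C@H]1C=CC=C[C@@H]21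
A7 | alternative 3 | anti-tricyclo[6.4.0.0(2,7)]dodeca-3,5,10-triene (meso) | C1=CC[C@@H]2[C@H](C1)[C@H]1C=CC=C[C@@H]21
A8 | alternative 3 | meso tetracyclo[6.4.0.0(2,7).0(3,6)]dodeca-4,10-diene | C1=CC[C@@H]2[C@H](C1)[C@H]1[C@@H]3C=C[C@@H]3[C@@H]21
A9 | alternative 3 | cyclooctatetraene | C1=CC=CC=CC=C1
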